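**Retrosynthetic overview**
- Flavone 5 ⇒ open-chain 1,3-diketone 4 by cutting the ring C aryl–oxygen bond O1–C8a (aryl C–H / enol O–H dehydrogenative coupling).
- Diketone 4 ⇒ ring B methyl ketone 2 + ring A ester 3 (crossed Claisen condensation).
- Ketone 2 ⇒ 1,2,3,5-tetramethoxybenzene 1 (Friedel–Crafts acetylation).
- Rings A and B are bought intact; the pyranone ring C is the only ring made, and it is closed in the last step.

**Assumptions**
- The target has no stereocentre and rotation about the C2–C1' bond is fast, so "single enantiomer" is taken as the achiral compound as drawn.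
- 1 and 3 are taken to be inexpensive catalogue compounds.

**Step 1**
Reactants: 1 1,2,3,5-tetramethoxybenzene
Product: 2 1-(2,3,4,6-tetramethoxyphenyl)ethan-1-one
Conditions: Ac2O (1.5 equiv), Sc(OTf)3 (10 mol%), MeNO2, 50 °C
Reagents that add atoms: acetic anhydride, CC(=O)OC(C)=O
Why: Friedel–Crafts acylation; the two free positions of 1 are equivalent and each lies ortho/para to three methoxy groups, so a single ketone forms, the acetyl group deactivates the ring against a second acylation, and the mild catalytic Lewis acid spares the aryl methyl ethers (no stereocentre is formed).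

**Step 2**
Reactants: 2 1-(2,3,4,6-tetramethoxyphenyl)ethan-1-one; 3 methyl 2,3-dimethoxybenzoate
Product: 4 1-(2,3-dimethoxyphenyl)-3-(2,3,4,6-tetramethoxyphenyl)propane-1,3-dione
Conditions: NaH (2.5 equiv), THF, reflux; then 1 M aq. HCl
Reagents that add atoms: none
Why: Crossed Claisen condensation; only 2 can enolise, 3 has no α-hydrogen, the hindered carbonyl of 2 resists self-aldol reaction, and irreversible deprotonation of the acidic 1,3-diketone by excess NaH pulls the equilibrium to the product (no stereocentre is formed; 4 is mainly the chelated enol).

**Step 3**
Reactants: 4 1-(2,3-dimethoxyphenyl)-3-(2,3,4,6-tetramethoxyphenyl)propane-1,3-dione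
Product: 5 5,6-dimethoxy-2-(2,3,4,6-tetramethoxyphenyl)-4H-chromen-4-one (5,6,2',3',4',6'-hexamethoxyflavone)
Conditions: Pd(OAc)2 (10 mol%), IPr·HCl (1,3-bis(2,6-diisopropylphenyl)imidazolium chloride, 12 mol%), 4,5-diazafluoren-9-one (10 mol%), MesCO2Na (0.5 equiv), air (1 atm), mesitylene, 120 °C
Reagents that add atoms: none
Why: Proposed new method: an enol-directed aerobic dehydrogenative C–H/O–H cyclisation in which the enolate oxygen on C3 of 4 (the one next to ring B) binds divalent palladium, and carboxylate-assisted concerted metalation–deprotonation then cleaves the only C–H bond ortho to a carbonyl group in the molecule (C6 of the 2,3-dimethoxybenzoyl ring A, which is also para to its 3-methoxy group; both ortho positions of ring B carry OMe, so ring B cannot be palladated in a chelate) to give a seven-membered aryl–Pd–O palladacycle; C–O reductive elimination, favoured by the bulky N-heterocyclic carbene, forms the O1–C8a bond and closes ring C (the carbon-bound enolate tautomer could only close an impossible four-membered ring), and the zerovalent palladium released is reoxidised by air with the diazafluorenone ligand, so water is the only by-product and no electrophilic oxidant is present that could attack the diketone CH2 or the electron-rich ring B; the closest known reaction type is the palladium-catalysed phenol- or enol-directed C–H activation/C–O cyclisation of 2-arylphenols to dibenzofurans and of 3-aryl-4-hydroxycoumarins to coumestans under air, together with carboxylate-directed C–H lactonisation of biaryl-2-carboxylic acids through seven-membered palladacycles, and what is new is an acyclic 1,3-diketone enol as the directing nucleophile to build a 4-pyranone ring (no stereocentre is formed).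

**Compound list**
1 | 1,2,3,5-tetramethoxybenzene | COc1cc(OC)c(OC)c(OC)c1 | starting material
2 | 1-(2,3,4,6-tetramethoxyphenyl)ethan-1-one (2',3',4',6'-tetramethoxyacetophenone) | CC(=O)c1c(OC)cc(OC)c(OC)c1OC | intermediate
3 | methyl 2,3-dimethoxybenzoate | COC(=O)c1cccc(OC)c1OC | starting material
4 | 1-(2,3-dimethoxyphenyl)-3-(2,3,4,6-tetramethoxyphenyl)propane-1,3-dione (achiral) | COc1cccc(C(=O)CC(=O)c2c(OC)cc(OC)c(OC)c2OC)c1OC | intermediate
5 | 5,6-dimethoxy-2-(2,3,4,6-tetramethoxyphenyl)-4H-chromen-4-one (5,6,2',3',4',6'-hexamethoxyflavone, achiral) | COc1cc(OC)c(-c2cc(=O)c3c(OC)c(OC)ccc3o2)c(OC)c1OC | target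

**Total step count:** 3
**Longest linear sequence:** 3 steps (1 → 2 → 4 → 5; ester 3 enters at step 2)

**Steps most likely to fail**

1) Step 3 (the proposed new reaction). The diketonate may hold palladium as an unreactive O,O-chelate, the seven-membered palladacycle may form slowly, C–O reductive elimination from divalent palladium may be slow for an enolate oxygen, and the enolate may autoxidise in hot air. The fallback uses known chemistry, with a halide-based ring closure in place of C–H activation; it sets out from 2 and comes back to the route at 5. Commercial 6-bromo-2,3-dimethoxybenzoic acid is converted with (COCl)2 and cat. DMF in CH2Cl2 into 6-bromo-2,3-dimethoxybenzoyl chloride F1. The lithium enolate of 2 (LiHMDS, 3 equiv, THF, −78 °C, aq. HCl work-up) is C-acylated with it to give 1-(6-bromo-2,3-dimethoxyphenyl)-3-(2,3,4,6-tetramethoxyphenyl)propane-1,3-dione F2. Intramolecular Ullmann-type O-arylation of its enolate (copper monoiodide CuI 10 mol%, K2CO3, DMF, 110 °C) then closes ring C and gives 5; only the distal enolate oxygen can reach the C–Br carbon, so the regiochemistry is fixed.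

2) Step 2. The electron-rich, ortho-substituted ester 3 may react sluggishly, and retro-Claisen cleavage may erode the yield. The fallback replaces ester acylation by aldol addition and oxidation; it sets out from 2 and comes back at 4. The lithium enolate of 2 (LiHMDS, 1.1 equiv, THF, −78 °C) is added to commercial 2,3-dimethoxybenzaldehyde and quenched cold with AcOH to give racemic 3-(2,3-dimethoxyphenyl)-3-hydroxy-1-(2,3,4,6-tetramethoxyphenyl)propan-1-one F3. Oxidation with Dess–Martin periodinane (CH2Cl2, rt) gives 4; the carbinol stereocentre is erased, so its configuration is irrelevant.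

3) Step 1. The catalyst may be inhibited by the chelating product, or a methoxy group ortho to the new ketone may be cleaved. The fallback replaces electrophilic substitution by directed ortho-metalation; it sets out from 1 and comes back at 2. n-BuLi and TMEDA (THF, 0 °C) lithiate 1 at the position flanked by two methoxy groups to give (2,3,4,6-tetramethoxyphenyl)lithium F4. This is quenched with N-methoxy-N-methylacetamide (−78 °C to rt, aq. HCl work-up) to give 2.

**Further compounds**
F1 | step 3 | 6-bromo-2,3-dimethoxybenzoyl chloride | COc1ccc(Br)c(C(Cl)=O)c1OC
F2 | step 3 | 1-(6-bromo-2,3-dimethoxyphenyl)-3-(2,3,4,6-tetramethoxyphenyl)propane-1,3-dione | COc1ccc(Br)c(C(=O)CC(=O)c2c(OC)cc(OC)c(OC)c2OC)c1OC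
F3 | step 2 | racemic 3-(2,3-dimethoxyphenyl)-3-hydroxy-1-(2,3,4,6-tetramethoxyphenyl)propan-1-one | COc1cccc(C(O)CC(=O)c2c(OC)cc(OC)c(OC)c2OC)c1OC
F4 | step 1 | (2,3,4,6-tetramethoxyphenyl)lithium | [Li]c1c(OC)cc(OC)c(OC)c1OC
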